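**Assumption:** the SMILES is read as drawn: the flavan (lower) unit is (2R,3R) and is joined through C6 of ring A; the ring-opened (upper) unit is R at both the ester-bearing carbon and the diarylmethine carbon. MBn = 4-methylbenzyl. This route is a paper design and has not been run.

## Retrosynthetic overview

1. Target 27 ⇐ global hydrogenolysis of 26; 26 ⇐ Friedel–Crafts bond C6 (ring A, lower unit)–C2 (open unit) between the 8-bromo flavan gallate 23 and the acyloxonium ion from chloro ester 25.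
2. 23 ⇐ 22 ⇐ ring expansion of the dihydrobenzofuran ester 21 (ring oxygen and gallate change places): ring C of the lower unit, its cis C2/C3 centres and its gallate arise in one step.
3. 21 and 25 both ⇐ one (2R,3R)-epoxide 18 (5-exo phenoxide opening then Mitsunobu inversion for 21; acyl chloride opening for 25).
4. 18 ⇐ (E)-1,3-diarylpropene 16 ⇐ ring A phenol 4 + allylic alcohol 15 (aryllithium 14 + acrolein 13); acid 12 from the same aryl bromide 9 through Grignard reagent 11 + CO2.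
5. All six benzene rings come from resorcinol. Rings are formed in the order oxirane (step 9) → dihydrofuran (step 10) → pyran ring C (step 12); the upper unit stays open.

## Route

Step 1
Reactants: 1 resorcinol
Product: 2 1,3-bis(MBnO)benzene
Conditions: 4-methylbenzyl bromide, K2CO3, DMF, 60 °C
Reagents that add atoms: 4-methylbenzyl bromide, Cc1ccc(CBr)cc1
Why: Williamson ether synthesis; the 4-methylbenzyl rings have no C–H bond without an ortho substituent, so they stay inert in the borylation of step 2 and still leave by hydrogenolysis at the end.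

Step 2
Reactants: 2 1,3-bis(MBnO)benzene
Product: 4 3,5-bis(MBnO)phenol, via aryl pinacol boronate 3 (not isolated)
Conditions: [Ir(OMe)(cod)]2 (1.5 mol%), 4,4′-di-tert-butyl-2,2′-bipyridine (3 mol%), HBpin, THF, 80 °C; then aq. KHSO5 (as 2KHSO5·KHSO4·K2SO4), acetone, rt
Reagents that add atoms: pinacolborane, CC1(C)OBOC1(C)C (boron and pinacolate of 3); potassium peroxymonosulfate, [K+].[O-]S(=O)(=O)OO (the new phenol oxygen of 4)
Why: sterically controlled iridium-catalysed C–H borylation reaches only C5 (the one C–H without an ortho neighbour), and one-pot boronate oxidation gives the ring A phenol.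

Step 3
Reactants: 2 1,3-bis(MBnO)benzene
Product: 7 2,6-bis(MBnO)phenol, via aryllithium 5 (not isolated), via lithium aryltrimethoxyborate 6 (not isolated)
Conditions: n-BuLi, THF, 0 °C; B(OMe)3, −78 °C → rt; 30% H2O2, 0 °C → rt
Reagents that add atoms: n-butyllithium, [Li]CCCC (lithium of 5 and 6); trimethyl borate, COB(OC)OC (in 6); hydrogen peroxide, OO (the new phenol oxygen of 7)
Why: directed ortho-lithiation between the two ether oxygens, borate trapping and oxidation install the third oxygen of the pyrogallol pattern.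

Step 4
Reactants: 7 2,6-bis(MBnO)phenol
Product: 9 5-bromo-1,2,3-tris(MBnO)benzene, via bromophenol 8 (not isolated)
Conditions: NBS (1.0 equiv), DMF, 0 °C, dark; then K2CO3, 4-methylbenzyl bromide, 50 °C
Reagents that add atoms: N-bromosuccinimide, O=C1CCC(=O)N1Br; 4-methylbenzyl bromide, Cc1ccc(CBr)cc1
Why: electrophilic bromination goes para to the free phenol (both ortho positions are blocked), and Williamson etherification in the same pot gives the aryl bromide that serves as source of rings B and of both galloyl groups.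

Step 5
Reactants: 9 5-bromo-1,2,3-tris(MBnO)benzene; 10 carbon dioxide
Product: 12 3,4,5-tris(MBnO)benzoic acid, via arylmagnesium bromide 11 (not isolated)
Conditions: Mg turnings (activated with a crystal of I2), THF, 50 °C; CO2 (g), −20 °C → rt; aq. HCl
Reagents that add atoms: magnesium, [Mg] (magnesium of 11)
Why: Grignard formation by magnesium insertion into the aryl bromide followed by carboxylation gives the protected gallic acid; the bromomagnesium carboxylate does not take up a second aryl group, so no diaryl ketone forms.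

Step 6
Reactants: 9 5-bromo-1,2,3-tris(MBnO)benzene; 13 acrolein
Product: 15 (±)-1-[3,4,5-tris(MBnO)phenyl]prop-2-en-1-ol, via aryllithium 14 (not isolated)
Conditions: n-BuLi, THF, −78 °C; acrolein, −78 °C; H2O
Reagents that add atoms: n-butyllithium, [Li]CCCC (lithium of 14)
Why: bromine–lithium exchange and clean 1,2-addition of the hard aryllithium to acrolein at low temperature give the allylic alcohol; its stereocentre is erased in step 7.

Step 7
Reactants: 4 3,5-bis(MBnO)phenol; 15 (±)-1-[3,4,5-tris(MBnO)phenyl]prop-2-en-1-ol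
Product: 16 2-[(2E)-3-{3,4,5-tris(MBnO)phenyl}prop-2-en-1-yl]-3,5-bis(MBnO)phenol
Conditions: H2SO4 on SiO2 (cat.), CH2Cl2, rt; 4 in two-fold excess
Reagents that add atoms: none
Why: Friedel–Crafts allylation; the aryl-stabilised allyl cation is attacked at its terminal carbon by the carbon ortho to the phenol OH, giving the conjugated (E)-1,3-diarylpropene known for the benzyl analogues.

Step 8
Reactants: 16 2-[(2E)-3-{3,4,5-tris(MBnO)phenyl}prop-2-en-1-yl]-3,5-bis(MBnO)phenol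
Product: 17 benzyl 2-[(2E)-3-{3,4,5-tris(MBnO)phenyl}prop-2-en-1-yl]-3,5-bis(MBnO)phenyl carbonate
Conditions: benzyl chloroformate, K2CO3, acetone, 0 °C → rt
Reagents that add atoms: benzyl chloroformate, O=C(Cl)OCc1ccccc1
Why: O-acylation to the aryl benzyl carbonate, which protects the phenol during epoxidation, is non-nucleophilic in step 15, comes off with methanol in step 10 and by hydrogenolysis in step 16.

Step 9
Reactants: 17 benzyl 2-[(2E)-3-{3,4,5-tris(MBnO)phenyl}prop-2-en-1-yl]-3,5-bis(MBnO)phenyl carbonate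
Product: 18 benzyl 2-{[(2R,3R)-3-{3,4,5-tris(MBnO)phenyl}oxiran-2-yl]methyl}-3,5-bis(MBnO)phenyl carbonate
Conditions: Shi's D-fructose-derived ketone (1.0 equiv, recoverable), KHSO5 (as 2KHSO5·KHSO4·K2SO4), NaHCO3, MeCN–CH2(OMe)2–H2O, pH 7.5–8, 0 °C
Reagents that add atoms: potassium peroxymonosulfate, [K+].[O-]S(=O)(=O)OO
Why: Shi asymmetric epoxidation; the chiral dioxirane delivers oxygen to one face of the trans-disubstituted styrene-type alkene through the spiro transition state and sets both epoxide centres R,R, as for trans-β-alkylstyrenes, while the near-neutral pH spares the carbonate.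

Step 10
Reactants: 18 benzyl 2-{[(2R,3R)-3-{3,4,5-tris(MBnO)phenyl}oxiran-2-yl]methyl}-3,5-bis(MBnO)phenyl carbonate
Product: 20 (R)-[(2S)-4,6-bis(MBnO)-2,3-dihydro-1-benzofuran-2-yl][3,4,5-tris(MBnO)phenyl]methanol, via epoxy phenol 19 (not isolated)
Conditions: K2CO3, MeOH–THF, 0 °C → rt
Reagents that add atoms: none
Why: carbonate methanolysis frees the phenoxide, which opens the epoxide by 5-exo-tet SN2 attack at the nearer carbon (inversion there, carbinol carbon untouched), the usual base-mediated mode of 2-(epoxyalkyl)phenols, giving the erythro dihydrobenzofuran carbinol.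

Step 11
Reactants: 20 (R)-[(2S)-4,6-bis(MBnO)-2,3-dihydro-1-benzofuran-2-yl][3,4,5-tris(MBnO)phenyl]methanol; 12 3,4,5-tris(MBnO)benzoic acid
Product: 21 (S)-[(2S)-4,6-bis(MBnO)-2,3-dihydro-1-benzofuran-2-yl][3,4,5-tris(MBnO)phenyl]methyl 3,4,5-tris(MBnO)benzoate
Conditions: PPh3, DIAD, THF, 0 °C → rt
Reagents that add atoms: none
Why: Mitsunobu esterification with SN2 inversion at the carbinol carbon converts the erythro alcohol into the threo (S,S) gallate needed for the ring expansion.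

Step 12
Reactants: 21 (S)-[(2S)-4,6-bis(MBnO)-2,3-dihydro-1-benzofuran-2-yl][3,4,5-tris(MBnO)phenyl]methyl 3,4,5-tris(MBnO)benzoate
Product: 22 (2R,3R)-5,7-bis(MBnO)-2-[3,4,5-tris(MBnO)phenyl]-3,4-dihydro-2H-1-benzopyran-3-yl 3,4,5-tris(MBnO)benzoate
Conditions: Sc(OSO2CF3)3 (10 mol%), 2,6-di-tert-butyl-4-methylpyridine (15 mol%), 4 Å MS, CH2Cl2, −20 °C → rt
Reagents that add atoms: none
Why: Proposed new method: the Lewis acid ionises the benzylic C–O bond of the ester with backside participation of the ring oxygen to give a bicyclic oxiranium/galloate contact ion pair, and the carbonyl oxygen of the same galloate opens it at the former ring carbon anti to that oxygen, so the five-membered ring becomes ring C, both carbons are inverted ((S,S) → 2R,3R, cis) and the gallate ends on C3; return to the benzylic carbon only regenerates 21, whereas the cis flavan ester is non-benzylic and its axial ester is not antiperiplanar to the C2–O1 bond, so it cannot re-ionise and collects the material; the closest known reaction types are the zinc acetate-mediated expansion of 2-(1-sulfonyloxyalkyl)tetrahydrofurans to 3-acetoxytetrahydropyrans through bicyclic oxonium ions, the prolinol to 3-acyloxypiperidine expansion through aziridinium ions, and the ring contraction of flavan-3-ols to 2-(α-fluorobenzyl)dihydrobenzofurans through the same oxiranium ion, run here in the opposite sense.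

Step 13
Reactants: 22 (2R,3R)-5,7-bis(MBnO)-2-[3,4,5-tris(MBnO)phenyl]-3,4-dihydro-2H-1-benzopyran-3-yl 3,4,5-tris(MBnO)benzoate
Product: 23 (2R,3R)-8-bromo-5,7-bis(MBnO)-2-[3,4,5-tris(MBnO)phenyl]-3,4-dihydro-2H-1-benzopyran-3-yl 3,4,5-tris(MBnO)benzoate
Conditions: NBS (1.05 equiv), CH2Cl2, −78 → −20 °C, dark
Reagents that add atoms: N-bromosuccinimide, O=C1CCC(=O)N1Br
Why: electrophilic aromatic bromination at C8, the most nucleophilic position of 5,7-di-O-alkyl flavans, blocks that site so that only C6 can react in step 15; the bromine leaves in step 16.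

Step 14
Reactants: 12 3,4,5-tris(MBnO)benzoic acid; 18 benzyl 2-{[(2R,3R)-3-{3,4,5-tris(MBnO)phenyl}oxiran-2-yl]methyl}-3,5-bis(MBnO)phenyl carbonate
Product: 25 (1S,2R)-3-[2-{[(benzyloxy)carbonyl]oxy}-4,6-bis(MBnO)phenyl]-1-chloro-1-[3,4,5-tris(MBnO)phenyl]propan-2-yl 3,4,5-tris(MBnO)benzoate, via acid chloride 24 (not isolated)
Conditions: 12, (COCl)2, cat. DMF, CH2Cl2, 0 °C → rt, evaporate; then 18, Bu4NCl (10 mol%), CH2Cl2, 0 °C → rt
Reagents that add atoms: oxalyl chloride, O=C(Cl)C(=O)Cl (chlorine of 24 and 25)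
Why: acid chloride formation, then chloride-catalysed acylative epoxide opening in which chloride attacks the benzylic carbon with inversion and the epoxide oxygen becomes the ester with retention; the regioisomeric anti chloro ester, if formed, gives the same acyloxonium ion in step 15.

Step 15
Reactants: 25 (1S,2R)-3-[2-{[(benzyloxy)carbonyl]oxy}-4,6-bis(MBnO)phenyl]-1-chloro-1-[3,4,5-tris(MBnO)phenyl]propan-2-yl 3,4,5-tris(MBnO)benzoate; 23 (2R,3R)-8-bromo-5,7-bis(MBnO)-2-[3,4,5-tris(MBnO)phenyl]-3,4-dihydro-2H-1-benzopyran-3-yl 3,4,5-tris(MBnO)benzoate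
Product: 26 (1R,2R)-1-[(2R,3R)-8-bromo-5,7-bis(MBnO)-3-{[3,4,5-tris(MBnO)benzoyl]oxy}-2-{3,4,5-tris(MBnO)phenyl}-3,4-dihydro-2H-1-benzopyran-6-yl]-3-[2-{[(benzyloxy)carbonyl]oxy}-4,6-bis(MBnO)phenyl]-1-[3,4,5-tris(MBnO)phenyl]propan-2-yl 3,4,5-tris(MBnO)benzoate
Conditions: 23 (2.5 equiv, excess recovered), AgOSO2CF3 (1.3 equiv), 2,6-di-tert-butyl-4-methylpyridine (1.5 equiv), 4 Å MS, CH2Cl2, −40 → 0 °C
Reagents that add atoms: none
Why: Friedel–Crafts alkylation with neighbouring-group participation; silver pulls off chloride while the vicinal gallate closes to the trans acyloxonium (1,3-dioxolan-2-ylium) ion, and C6 of 23, the only free ring A position, attacks the benzylic carbon anti to the departing oxygen, which sets the diarylmethine centre R and leaves the gallate on the neighbouring carbon.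

Step 16
Reactants: 26 (protected dimer named in step 15)
Product: 27 CNP0240551.1, (1R,2R)-1-[(2R,3R)-5,7-dihydroxy-3-(3,4,5-trihydroxybenzoyloxy)-2-(3,4,5-trihydroxyphenyl)-3,4-dihydro-2H-1-benzopyran-6-yl]-1-(3,4,5-trihydroxyphenyl)-3-(2,4,6-trihydroxyphenyl)propan-2-yl 3,4,5-trihydroxybenzoate
Conditions: H2 (1 atm), Pd(OH)2/C, Et3N (1.0 equiv), THF–MeOH, rt; acidic work-up under argon
Reagents that add atoms: none
Why: global hydrogenolysis removes the sixteen 4-methylbenzyl ethers, the benzyl carbonate (with loss of CO2) and the C8 bromine in one operation without touching the four stereocentres.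

## Compound list

1 | resorcinol (benzene-1,3-diol) | Oc1cccc(O)c1 | starting material
2 | 1,3-bis[(4-methylbenzyl)oxy]benzene | c1cc(OCc2ccc(C)cc2)cc(OCc2ccc(C)cc2)c1 | intermediate
3 | 2-{3,5-bis[(4-methylbenzyl)oxy]phenyl}-4,4,5,5-tetramethyl-1,3,2-dioxaborolane | CC1(C)OB(OC1(C)C)c1cc(OCc2ccc(C)cc2)cc(OCc2ccc(C)cc2)c1 | intermediate (not isolated)
4 | 3,5-bis[(4-methylbenzyl)oxy]phenol | Oc1cc(OCc2ccc(C)cc2)cc(OCc2ccc(C)cc2)c1 | intermediate
5 | {2,6-bis[(4-methylbenzyl)oxy]phenyl}lithium | [Li]c1c(OCc2ccc(C)cc2)cccc1OCc1ccc(C)cc1 | intermediate (not isolated)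
6 | lithium {2,6-bis[(4-methylbenzyl)oxy]phenyl}trimethoxyborate | [Li+].CO[B-](OC)(OC)c1c(OCc2ccc(C)cc2)cccc1OCc1ccc(C)cc1 | intermediate (not isolated)
7 | 2,6-bis[(4-methylbenzyl)oxy]phenol | Oc1c(OCc2ccc(C)cc2)cccc1OCc1ccc(C)cc1 | intermediate
8 | 4-bromo-2,6-bis[(4-methylbenzyl)oxy]phenol | Oc1c(OCc2ccc(C)cc2)cc(Br)cc1OCc1ccc(C)cc1 | intermediate (not isolated)
9 | 5-bromo-1,2,3-tris[(4-methylbenzyl)oxy]benzene | Brc1cc(OCc2ccc(C)cc2)c(OCc2ccc(C)cc2)c(OCc2ccc(C)cc2)c1 | intermediate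
10 | carbon dioxide | O=C=O | starting material
11 | {3,4,5-tris[(4-methylbenzyl)oxy]phenyl}magnesium bromide | Br[Mg]c1cc(OCc2ccc(C)cc2)c(OCc2ccc(C)cc2)c(OCc2ccc(C)cc2)c1 | intermediate (not isolated)
12 | 3,4,5-tris[(4-methylbenzyl)oxy]benzoic acid | OC(=O)c1cc(OCc2ccc(C)cc2)c(OCc2ccc(C)cc2)c(OCc2ccc(C)cc2)c1 | intermediate
13 | acrolein (prop-2-enal) | C=CC=O | starting material
14 | {3,4,5-tris[(4-methylbenzyl)oxy]phenyl}lithium | [Li]c1cc(OCc2ccc(C)cc2)c(OCc2ccc(C)cc2)c(OCc2ccc(C)cc2)c1 | intermediate (not isolated)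
15 | (±)-1-{3,4,5-tris[(4-methylbenzyl)oxy]phenyl}prop-2-en-1-ol | C=CC(O)c1cc(OCc2ccc(C)cc2)c(OCc2ccc(C)cc2)c(OCc2ccc(C)cc2)c1 | intermediate
16 | 2-[(2E)-3-{3,4,5-tris[(4-methylbenzyl)oxy]phenyl}prop-2-en-1-yl]-3,5-bis[(4-methylbenzyl)oxy]phenol | Oc1cc(OCc2ccc(C)cc2)cc(OCc2ccc(C)cc2)c1C/C=C/c1cc(OCc2ccc(C)cc2)c(OCc2ccc(C)cc2)c(OCc2ccc(C)cc2)c1 | intermediate
17 | benzyl 2-[(2E)-3-{3,4,5-tris[(4-methylbenzyl)oxy]phenyl}prop-2-en-1-yl]-3,5-bis[(4-methylbenzyl)oxy]phenyl carbonate | O=C(OCc1ccccc1)Oc1cc(OCc2ccc(C)cc2)cc(OCc2ccc(C)cc2)c1C/C=C/c1cc(OCc2ccc(C)cc2)c(OCc2ccc(C)cc2)c(OCc2ccc(C)cc2)c1 | intermediate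
18 | benzyl 2-{[(2R,3R)-3-{3,4,5-tris[(4-methylbenzyl)oxy]phenyl}oxiran-2-yl]methyl}-3,5-bis[(4-methylbenzyl)oxy]phenyl carbonate | O=C(OCc1ccccc1)Oc1cc(OCc2ccc(C)cc2)cc(OCc2ccc(C)cc2)c1C[C@H]1O[C@@H]1c1cc(OCc2ccc(C)cc2)c(OCc2ccc(C)cc2)c(OCc2ccc(C)cc2)c1 | intermediate
19 | 2-{[(2R,3R)-3-{3,4,5-tris[(4-methylbenzyl)oxy]phenyl}oxiran-2-yl]methyl}-3,5-bis[(4-methylbenzyl)oxy]phenol | Oc1cc(OCc2ccc(C)cc2)cc(OCc2ccc(C)cc2)c1C[C@H]1O[C@@H]1c1cc(OCc2ccc(C)cc2)c(OCc2ccc(C)cc2)c(OCc2ccc(C)cc2)c1 | intermediate (not isolated)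
20 | (R)-{(2S)-4,6-bis[(4-methylbenzyl)oxy]-2,3-dihydro-1-benzofuran-2-yl}{3,4,5-tris[(4-methylbenzyl)oxy]phenyl}methanol | O[C@H](c1cc(OCc2ccc(C)cc2)c(OCc2ccc(C)cc2)c(OCc2ccc(C)cc2)c1)[C@@H]1Cc2c(OCc3ccc(C)cc3)cc(OCc3ccc(C)cc3)cc2O1 | intermediate
21 | (S)-{(2S)-4,6-bis[(4-methylbenzyl)oxy]-2,3-dihydro-1-benzofuran-2-yl}{3,4,5-tris[(4-methylbenzyl)oxy]phenyl}methyl 3,4,5-tris[(4-methylbenzyl)oxy]benzoate | O=C(c1cc(OCc2ccc(C)cc2)c(OCc2ccc(C)cc2)c(OCc2ccc(C)cc2)c1)O[C@@H](c1cc(OCc2ccc(C)cc2)c(OCc2ccc(C)cc2)c(OCc2ccc(C)cc2)c1)[C@@H]1Cc2c(OCc3ccc(C)cc3)cc(OCc3ccc(C)cc3)cc2O1 | intermediate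
22 | (2R,3R)-5,7-bis[(4-methylbenzyl)oxy]-2-{3,4,5-tris[(4-methylbenzyl)oxy]phenyl}-3,4-dihydro-2H-1-benzopyran-3-yl 3,4,5-tris[(4-methylbenzyl)oxy]benzoate | O=C(c1cc(OCc2ccc(C)cc2)c(OCc2ccc(C)cc2)c(OCc2ccc(C)cc2)c1)O[C@@H]1Cc2c(OCc3ccc(C)cc3)cc(OCc3ccc(C)cc3)cc2O[C@@H]1c1cc(OCc2ccc(C)cc2)c(OCc2ccc(C)cc2)c(OCc2ccc(C)cc2)c1 | intermediate
23 | (2R,3R)-8-bromo-5,7-bis[(4-methylbenzyl)oxy]-2-{3,4,5-tris[(4-methylbenzyl)oxy]phenyl}-3,4-dihydro-2H-1-benzopyran-3-yl 3,4,5-tris[(4-methylbenzyl)oxy]benzoate | O=C(c1cc(OCc2ccc(C)cc2)c(OCc2ccc(C)cc2)c(OCc2ccc(C)cc2)c1)O[C@@H]1Cc2c(OCc3ccc(C)cc3)cc(OCc3ccc(C)cc3)c(Br)c2O[C@@H]1c1cc(OCc2ccc(C)cc2)c(OCc2ccc(C)cc2)c(OCc2ccc(C)cc2)c1 | intermediate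
24 | 3,4,5-tris[(4-methylbenzyl)oxy]benzoyl chloride | O=C(Cl)c1cc(OCc2ccc(C)cc2)c(OCc2ccc(C)cc2)c(OCc2ccc(C)cc2)c1 | intermediate (not isolated)
25 | (1S,2R)-3-(2-{[(benzyloxy)carbonyl]oxy}-4,6-bis[(4-methylbenzyl)oxy]phenyl)-1-chloro-1-{3,4,5-tris[(4-methylbenzyl)oxy]phenyl}propan-2-yl 3,4,5-tris[(4-methylbenzyl)oxy]benzoate | Cl[C@@H](c1cc(OCc2ccc(C)cc2)c(OCc2ccc(C)cc2)c(OCc2ccc(C)cc2)c1)[C@H](OC(=O)c1cc(OCc2ccc(C)cc2)c(OCc2ccc(C)cc2)c(OCc2ccc(C)cc2)c1)Cc1c(OC(=O)OCc2ccccc2)cc(OCc2ccc(C)cc2)cc1OCc1ccc(C)cc1 | intermediate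
26 | (1R,2R)-1-[(2R,3R)-8-bromo-5,7-bis[(4-methylbenzyl)oxy]-3-({3,4,5-tris[(4-methylbenzyl)oxy]benzoyl}oxy)-2-{3,4,5-tris[(4-methylbenzyl)oxy]phenyl}-3,4-dihydro-2H-1-benzopyran-6-yl]-3-(2-{[(benzyloxy)carbonyl]oxy}-4,6-bis[(4-methylbenzyl)oxy]phenyl)-1-{3,4,5-tris[(4-methylbenzyl)oxy]phenyl}propan-2-yl 3,4,5-tris[(4-methylbenzyl)oxy]benzoate | O=C(O[C@H](Cc1c(OC(=O)OCc2ccccc2)cc(OCc2ccc(C)cc2)cc1OCc1ccc(C)cc1)[C@H](c1cc(OCc2ccc(C)cc2)c(OCc2ccc(C)cc2)c(OCc2ccc(C)cc2)c1)c1c(OCc2ccc(C)cc2)c(Br)c2c(c1OCc1ccc(C)cc1)C[C@@H](OC(=O)c1cc(OCc3ccc(C)cc3)c(OCc3ccc(C)cc3)c(OCc3ccc(C)cc3)c1)[C@@H](c1cc(OCc3ccc(C)cc3)c(OCc3ccc(C)cc3)c(OCc3ccc(C)cc3)c1)O2)c1cc(OCc2ccc(C)cc2)c(OCc2ccc(C)cc2)c(OCc2ccc(C)cc2)c1 | intermediate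
27 | CNP0240551.1, (1R,2R)-1-[(2R,3R)-5,7-dihydroxy-3-(3,4,5-trihydroxybenzoyloxy)-2-(3,4,5-trihydroxyphenyl)-3,4-dihydro-2H-1-benzopyran-6-yl]-1-(3,4,5-trihydroxyphenyl)-3-(2,4,6-trihydroxyphenyl)propan-2-yl 3,4,5-trihydroxybenzoate | O=C(O[C@H](Cc1c(O)cc(O)cc1O)[C@H](c1cc(O)c(O)c(O)c1)c1c(O)cc2c(c1O)C[C@@H](OC(=O)c1cc(O)c(O)c(O)c1)[C@@H](c1cc(O)c(O)c(O)c1)O2)c1cc(O)c(O)c(O)c1 | target

## Step count and risks

Total step count: 16. Longest linear sequence: 13 steps (steps 1, 3, 4, 6, 7, 8, 9, 10, 11, 12, 13, 15, 16).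

**Step 12 (the proposed new ring expansion).** It can stall at benzylic return or leak through a free benzylic cation to the 2,3-trans flavan ester. The fallback uses known chemistry, sets out from epoxide 18 and comes back at 22. Acid-catalysed hydrolysis (HClO4, THF–H2O, 0 °C), with water attacking the benzylic carbon with inversion, gives benzyl 2-[(2R,3S)-2,3-dihydroxy-3-{3,4,5-tris[(4-methylbenzyl)oxy]phenyl}propyl]-3,5-bis[(4-methylbenzyl)oxy]phenyl carbonate F1. K2CO3 in MeOH removes the carbonate to give 2-[(2R,3S)-2,3-dihydroxy-3-{3,4,5-tris[(4-methylbenzyl)oxy]phenyl}propyl]-3,5-bis[(4-methylbenzyl)oxy]phenol F2. Intramolecular Mitsunobu etherification (PPh3, DIAD, THF), in which the phenol displaces the activated benzylic hydroxyl with inversion, closes ring C directly to (2R,3R)-5,7-bis[(4-methylbenzyl)oxy]-2-{3,4,5-tris[(4-methylbenzyl)oxy]phenyl}-3,4-dihydro-2H-1-benzopyran-3-ol F3. Esterification of F3 with acid 12 (EDC·HCl, DMAP, CH2Cl2) gives 22.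

**Step 15 (union at the hindered C6).** Attack on the acyloxonium ion may be slow, and ring A of 25 can compete as nucleophile. The fallback sets out from epoxide 18 and bromide 23 and comes back at 26. BF3·OEt2 (CH2Cl2, −78 → −40 °C, 23 in excess) lets C6 of 23 open the epoxide directly at the benzylic carbon with inversion. This gives (2R,3R)-8-bromo-6-[(1R,2R)-3-(2-{[(benzyloxy)carbonyl]oxy}-4,6-bis[(4-methylbenzyl)oxy]phenyl)-2-hydroxy-1-{3,4,5-tris[(4-methylbenzyl)oxy]phenyl}propyl]-5,7-bis[(4-methylbenzyl)oxy]-2-{3,4,5-tris[(4-methylbenzyl)oxy]phenyl}-3,4-dihydro-2H-1-benzopyran-3-yl 3,4,5-tris[(4-methylbenzyl)oxy]benzoate F4. Esterification of its free hydroxyl with acid 12 (EDC·HCl, DMAP, CH2Cl2) gives 26.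

**Step 11 (Mitsunobu inversion next to the ring oxygen).** Participation of that oxygen could give retention or early rearrangement to the trans series. The fallback sets out from alcohol 20 and comes back at 21. Dess–Martin periodinane (NaHCO3, CH2Cl2) gives {(2S)-4,6-bis[(4-methylbenzyl)oxy]-2,3-dihydro-1-benzofuran-2-yl}{3,4,5-tris[(4-methylbenzyl)oxy]phenyl}methanone F5. Reduction with LiB(s-Bu)3H (THF, −78 °C) under Felkin–Anh control gives the threo alcohol (S)-{(2S)-4,6-bis[(4-methylbenzyl)oxy]-2,3-dihydro-1-benzofuran-2-yl}{3,4,5-tris[(4-methylbenzyl)oxy]phenyl}methanol F6. Esterification with acid 12 (EDC·HCl, DMAP, CH2Cl2), with retention, gives 21.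

Further compounds
F1 | step 12 | benzyl 2-[(2R,3S)-2,3-dihydroxy-3-{3,4,5-tris[(4-methylbenzyl)oxy]phenyl}propyl]-3,5-bis[(4-methylbenzyl)oxy]phenyl carbonate | O[C@@H](c1cc(OCc2ccc(C)cc2)c(OCc2ccc(C)cc2)c(OCc2ccc(C)cc2)c1)[C@H](O)Cc1c(OC(=O)OCc2ccccc2)cc(OCc2ccc(C)cc2)cc1OCc1ccc(C)cc1
F2 | step 12 | 2-[(2R,3S)-2,3-dihydroxy-3-{3,4,5-tris[(4-methylbenzyl)oxy]phenyl}propyl]-3,5-bis[(4-methylbenzyl)oxy]phenol | O[C@@H](c1cc(OCc2ccc(C)cc2)c(OCc2ccc(C)cc2)c(OCc2ccc(C)cc2)c1)[C@H](O)Cc1c(O)cc(OCc2ccc(C)cc2)cc1OCc1ccc(C)cc1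
F3 | step 12 | (2R,3R)-5,7-bis[(4-methylbenzyl)oxy]-2-{3,4,5-tris[(4-methylbenzyl)oxy]phenyl}-3,4-dihydro-2H-1-benzopyran-3-ol | O[C@@H]1Cc2c(OCc3ccc(C)cc3)cc(OCc3ccc(C)cc3)cc2O[C@@H]1c1cc(OCc2ccc(C)cc2)c(OCc2ccc(C)cc2)c(OCc2ccc(C)cc2)c1
F4 | step 15 | (2R,3R)-8-bromo-6-[(1R,2R)-3-(2-{[(benzyloxy)carbonyl]oxy}-4,6-bis[(4-methylbenzyl)oxy]phenyl)-2-hydroxy-1-{3,4,5-tris[(4-methylbenzyl)oxy]phenyl}propyl]-5,7-bis[(4-methylbenzyl)oxy]-2-{3,4,5-tris[(4-methylbenzyl)oxy]phenyl}-3,4-dihydro-2H-1-benzopyran-3-yl 3,4,5-tris[(4-methylbenzyl)oxy]benzoate | O[C@H](Cc1c(OC(=O)OCc2ccccc2)cc(OCc2ccc(C)cc2)cc1OCc1ccc(C)cc1)[C@H](c1cc(OCc2ccc(C)cc2)c(OCc2ccc(C)cc2)c(OCc2ccc(C)cc2)c1)c1c(OCc2ccc(C)cc2)c(Br)c2c(c1OCc1ccc(C)cc1)C[C@@H](OC(=O)c1cc(OCc3ccc(C)cc3)c(OCc3ccc(C)cc3)c(OCc3ccc(C)cc3)c1)[C@@H](c1cc(OCc3ccc(C)cc3)c(OCc3ccc(C)cc3)c(OCc3ccc(C)cc3)c1)O2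
F5 | step 11 | {(2S)-4,6-bis[(4-methylbenzyl)oxy]-2,3-dihydro-1-benzofuran-2-yl}{3,4,5-tris[(4-methylbenzyl)oxy]phenyl}methanone | O=C(c1cc(OCc2ccc(C)cc2)c(OCc2ccc(C)cc2)c(OCc2ccc(C)cc2)c1)[C@@H]1Cc2c(OCc3ccc(C)cc3)cc(OCc3ccc(C)cc3)cc2O1
F6 | step 11 | (S)-{(2S)-4,6-bis[(4-methylbenzyl)oxy]-2,3-dihydro-1-benzofuran-2-yl}{3,4,5-tris[(4-methylbenzyl)oxy]phenyl}methanol | O[C@@H](c1cc(OCc2ccc(C)cc2)c(OCc2ccc(C)cc2)c(OCc2ccc(C)cc2)c1)[C@@H]1Cc2c(OCc3ccc(C)cc3)cc(OCc3ccc(C)cc3)cc2O1
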